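The quinone ring (C1 and C4 carbonyls, OH on C2 and C5, methyl on C3, the C19 chain on C6) is not taken from an arene but grown from the four-membered ring of a squarate. A 4-hydroxycyclobutenone carrying the chain, an isopropoxy group and a 2-ethoxy-1-methylvinyl group is heated: 4π ring opening gives a dienylketene, 6π closure joins the ketene carbon (future C1) to the ethoxy-bearing vinyl carbon (future C2), and all six ring substituents arrive in the correct order in one operation. The precursor comes from diisopropyl squarate by two successive organolithium additions; the E olefin is bought in (E)-dec-5-en-1-ol.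

Key step: step 8

Remark: the target has no stereocentre; its only stereochemical element is the E double bond C14=C15 of the side chain, so "single enantiomer" is read as "single E isomer". (E)-Dec-5-en-1-ol, 9-bromonon-1-ene, diisopropyl squarate and ethyl prop-1-enyl ether are taken as commercially available.

Step 1
Reactants: 1 (E)-dec-5-en-1-ol
Product: 2 (E)-dec-5-en-1-yl 4-methylbenzenesulfonate
Conditions: TsCl, Et3N, DMAP (cat.), CH2Cl2, 0 °C to rt
Reagents that add atoms: p-toluenesulfonyl chloride, Cc1ccc(cc1)S(Cl)(=O)=O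
Why: Standard tosylation of a primary alcohol, which leaves the remote E double bond of the purchased alcohol untouched.

Step 2
Reactants: 3 9-bromonon-1-ene; 2 (E)-dec-5-en-1-yl 4-methylbenzenesulfonate
Product: 5 (E)-nonadeca-1,14-diene, via Grignard reagent 4 (not isolated)
Conditions: 3, Mg, THF, rt; then 2, Li2CuCl4 (cat.), THF, −78 °C to rt
Reagents that add atoms: none
Why: Copper-catalysed sp3–sp3 coupling of a primary alkyl Grignard reagent with a primary tosylate (Kochi–Schlosser type), run with the olefin-bearing partner as the electrophile so that no radical arises at its hex-5-enyl position and the E geometry is carried over unchanged.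

Step 3
Reactants: 5 (E)-nonadeca-1,14-diene
Product: 7 (E)-nonadec-14-en-1-ol, via alkylborane 6 (not isolated)
Conditions: 9-BBN (1.05 equiv), THF, 0 °C to rt; then NaOH, H2O2, 0 °C to rt
Reagents that add atoms: hydrogen peroxide, OO
Why: Brown hydroboration–oxidation, in which 9-BBN adds anti-Markovnikov to the monosubstituted terminal alkene far faster than to the internal E-disubstituted one, so that the primary alcohol should result.

Step 4
Reactants: 7 (E)-nonadec-14-en-1-ol
Product: 8 (E)-1-iodononadec-14-ene
Conditions: I2, PPh3, imidazole, CH2Cl2, 0 °C to rt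
Reagents that add atoms: iodine, II
Why: Appel-type iodination (PPh3/I2/imidazole), an SN2 displacement of the oxyphosphonium ion at a primary carbon that does not touch the alkene.

Step 5
Reactants: 8 (E)-1-iodononadec-14-ene; 9 diisopropyl squarate (3,4-di(propan-2-yloxy)cyclobut-3-ene-1,2-dione)
Product: 12 3-[(E)-nonadec-14-en-1-yl]-4-(propan-2-yloxy)cyclobut-3-ene-1,2-dione, via alkyllithium 10 (not isolated), via squarate adduct 11 (not isolated)
Conditions: 8, t-BuLi (2.1 equiv), Et2O–pentane, −78 °C to rt; then 9, THF, −78 °C; aq. HCl quench; conc. HCl (cat.), CH2Cl2, rt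
Reagents that add atoms: water, O
Why: Iodine–lithium exchange gives the primary alkyllithium, which adds 1,2 to one carbonyl of the squarate, and acid then ionises the tertiary allylic alcohol so that water adds at the alkoxy carbon and isopropanol is lost (the standard squarate route to 3-alkyl-4-alkoxycyclobutenediones).

Step 6
Reactants: 13 ethyl prop-1-enyl ether (commercial E/Z mixture)
Product: 15 (Z)-2-bromo-1-ethoxyprop-1-ene (Br cis to OEt), via dibromide 14 (not isolated)
Conditions: Br2, CH2Cl2, −78 °C; then PhNEt2, 95 °C; fractional distillation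
Reagents that add atoms: bromine, BrBr
Why: Bromine addition to an enol ether followed by amine-induced loss of HBr through the oxocarbenium ion is the standard preparation of β-bromo enol ethers (as for (Z)-1-bromo-2-ethoxyethene), and the Z isomer, expected to predominate, is taken by distillation because only it leads to a stable lithium reagent.

Step 7
Reactants: 15 (Z)-2-bromo-1-ethoxyprop-1-ene; 12 3-[(E)-nonadec-14-en-1-yl]-4-(propan-2-yloxy)cyclobut-3-ene-1,2-dione
Product: 17 4-[(Z)-1-ethoxyprop-1-en-2-yl]-4-hydroxy-2-[(E)-nonadec-14-en-1-yl]-3-(propan-2-yloxy)cyclobut-2-en-1-one (racemic), via vinyllithium 16 (not isolated)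
Conditions: 15, t-BuLi (2.0 equiv), Et2O, −78 °C; cannulated into 12, THF, −78 °C; aq. NH4Cl, −78 °C; used crude
Reagents that add atoms: none
Why: Bromine–lithium exchange with retention gives a cis-β-ethoxyvinyllithium (Li and OEt syn, so anti elimination is not available at −78 °C), which adds 1,2 to the more electrophilic carbonyl of 12, the one attached to the isopropoxy-bearing carbon and not deactivated as a vinylogous ester; the new carbinol centre forms racemic and is destroyed in step 8.

Step 8
Reactants: 17 4-[(Z)-1-ethoxyprop-1-en-2-yl]-4-hydroxy-2-[(E)-nonadec-14-en-1-yl]-3-(propan-2-yloxy)cyclobut-2-en-1-one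
Product: 21 2-ethoxy-3-methyl-6-[(E)-nonadec-14-en-1-yl]-5-(propan-2-yloxy)cyclohexa-2,5-diene-1,4-dione, via dienylketene 18 (not isolated), via cyclohexadienone 19 (not isolated), via hydroquinone 20 (not isolated)
Conditions: p-xylene (dilute), 138 °C, Ar; then Ag2O, Et2O, rt
Reagents that add atoms: none
Why: Heating should open the cyclobutenone C1–C4 bond by a conrotatory 4π electrocyclic reaction in which the donor hydroxyl on C4 rotates outward, so that the ethoxypropenyl group lies cis to the ketene in dienylketene 18; a disrotatory 6π electrocyclization then bonds the ketene carbon to the ethoxy-bearing vinyl carbon (cyclohexadienone 19), enolization gives hydroquinone 20, and Ag2O oxidizes it to quinone 21. The closest known reaction type is the Moore–Liebeskind thermal rearrangement of 4-alkenyl-4-hydroxycyclobutenones to hydroquinones and quinones. The only ring formed is the quinone carbocycle, closed in the 6π-electrocyclic mode, and the sp3 carbon of 19 is transient, so no stereocentre has to be controlled. Regiochemistry follows from connectivity alone: cyclobutenone C1, C2 (chain), C3 (O-iPr), C4 and the vinyl carbons C(CH3) and CH(OEt) become quinone C1, C6, C5, C4, C3 and C2. The selectivity needed is outward rotation of OH in preference to the alkenyl group, which the strong donor character of the hydroxyl secures, and ring closure must outrun ketene side reactions, which the unhindered, electrophilic ketene terminus should allow even with the ethoxy group on the inside of the triene. The isolated E double bond of the chain is a spectator.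

Step 9
Reactants: 21 2-ethoxy-3-methyl-6-[(E)-nonadec-14-en-1-yl]-5-(propan-2-yloxy)cyclohexa-2,5-diene-1,4-dione
Product: 22 2,5-dihydroxy-3-methyl-6-[(E)-nonadec-14-en-1-yl]cyclohexa-2,5-diene-1,4-dione (target)
Conditions: 2 M NaOH, EtOH–H2O, 70 °C, Ar; then 2 M HCl
Reagents that add atoms: sodium hydroxide, [Na+].[OH-]
Why: Both alkoxy groups are vinylogous esters and should be exchanged for hydroxide by conjugate addition–elimination (vinylogous saponification), driven by the stable dianion of the 2,5-dihydroxyquinone, which acid then protonates; the isolated alkene is inert to base.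

Compound list
1 | (E)-dec-5-en-1-ol | CCCC/C=C/CCCCO | starting material
2 | (E)-dec-5-en-1-yl 4-methylbenzenesulfonate | CCCC/C=C/CCCCOS(=O)(=O)c1ccc(C)cc1 | intermediate
3 | 9-bromonon-1-ene | C=CCCCCCCCBr | starting material
4 | non-8-en-1-ylmagnesium bromide (not isolated) | C=CCCCCCCC[Mg]Br | intermediate
5 | (E)-nonadeca-1,14-diene | CCCC/C=C/CCCCCCCCCCCC=C | intermediate
6 | 9-[(E)-nonadec-14-en-1-yl]-9-borabicyclo[3.3.1]nonane (not isolated) | CCCC/C=C/CCCCCCCCCCCCCB1C2CCCC1CCC2 | intermediate
7 | (E)-nonadec-14-en-1-ol | CCCC/C=C/CCCCCCCCCCCCCO | intermediate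
8 | (E)-1-iodononadec-14-ene | CCCC/C=C/CCCCCCCCCCCCCI | intermediate
9 | diisopropyl squarate, 3,4-di(propan-2-yloxy)cyclobut-3-ene-1,2-dione | CC(C)OC1=C(OC(C)C)C(=O)C1=O | starting material
10 | [(E)-nonadec-14-en-1-yl]lithium (not isolated) | CCCC/C=C/CCCCCCCCCCCCC[Li] | intermediate
11 | 4-hydroxy-4-[(E)-nonadec-14-en-1-yl]-2,3-di(propan-2-yloxy)cyclobut-2-en-1-one (racemic, not isolated) | CCCC/C=C/CCCCCCCCCCCCCC1(O)C(OC(C)C)=C(OC(C)C)C1=O | intermediate
12 | 3-[(E)-nonadec-14-en-1-yl]-4-(propan-2-yloxy)cyclobut-3-ene-1,2-dione | CCCC/C=C/CCCCCCCCCCCCCC1=C(OC(C)C)C(=O)C1=O | intermediate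
13 | ethyl prop-1-enyl ether (commercial E/Z mixture) | CCOC=CC | starting material
14 | 1,2-dibromo-1-ethoxypropane (diastereomer mixture, not isolated) | CCOC(Br)C(C)Br | intermediate
15 | (Z)-2-bromo-1-ethoxyprop-1-ene (Br cis to OEt) | CCO/C=C(/C)Br | intermediate
16 | [(E)-1-ethoxyprop-1-en-2-yl]lithium (Li cis to OEt, not isolated) | CCO/C=C(/C)[Li] | intermediate
17 | 4-[(Z)-1-ethoxyprop-1-en-2-yl]-4-hydroxy-2-[(E)-nonadec-14-en-1-yl]-3-(propan-2-yloxy)cyclobut-2-en-1-one (racemic) | CCO/C=C(/C)C1(O)C(OC(C)C)=C(CCCCCCCCCCCCC/C=C/CCCC)C1=O | intermediate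
18 | (3Z,5Z)-6-ethoxy-4-hydroxy-5-methyl-2-[(E)-nonadec-14-en-1-yl]-3-(propan-2-yloxy)hexa-1,3,5-trien-1-one, the dienylketene (not isolated) | O=C=C(CCCCCCCCCCCCC/C=C/CCCC)/C(OC(C)C)=C(O)\C(C)=C/OCC | intermediate
19 | 6-ethoxy-4-hydroxy-5-methyl-2-[(E)-nonadec-14-en-1-yl]-3-(propan-2-yloxy)cyclohexa-2,4-dien-1-one (racemic, not isolated) | CCOC1C(=O)C(CCCCCCCCCCCCC/C=C/CCCC)=C(OC(C)C)C(O)=C1C | intermediate
20 | 2-ethoxy-3-methyl-6-[(E)-nonadec-14-en-1-yl]-5-(propan-2-yloxy)benzene-1,4-diol (not isolated) | CCOc1c(C)c(O)c(OC(C)C)c(CCCCCCCCCCCCC/C=C/CCCC)c1O | intermediate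
21 | 2-ethoxy-3-methyl-6-[(E)-nonadec-14-en-1-yl]-5-(propan-2-yloxy)cyclohexa-2,5-diene-1,4-dione | CCOC1=C(C)C(=O)C(OC(C)C)=C(CCCCCCCCCCCCC/C=C/CCCC)C1=O | intermediate
22 | 2,5-dihydroxy-3-methyl-6-[(E)-nonadec-14-en-1-yl]cyclohexa-2,5-diene-1,4-dione | CCCC/C=C/CCCCCCCCCCCCCC1=C(O)C(=O)C(C)=C(O)C1=O | target

Total step count: 9. Longest linear sequence: 8 steps (steps 1, 2, 3, 4, 5, 7, 8, 9 from (E)-dec-5-en-1-ol); step 6 is a one-step branch.

Steps most likely to fail

Step 8. The ketene may be diverted before ring closure. Possible diversions are capture by the C4 hydroxyl after inward rotation (giving a butenolide), oligomerisation if the inward ethoxy group slows the 6π closure, or loss of ethanol from the cyclohexadienone in place of enolization. The fallback uses no ring construction; it sets out from iodide 8 and comes back to the route at target 22. Purchased 1,2,4,5-tetramethoxybenzene F1 is lithiated (n-BuLi, THF, 0 °C) and methylated with MeI to 1,2,4,5-tetramethoxy-3-methylbenzene F2. A second ortho-lithiation (n-BuLi, TMEDA, THF) and alkylation with 8 should give 1,2,4,5-tetramethoxy-3-methyl-6-[(E)-nonadec-14-en-1-yl]benzene F3. Oxidative demethylation with ceric ammonium nitrate (MeCN–H2O, 0 °C) should give 2,5-dimethoxy-3-methyl-6-[(E)-nonadec-14-en-1-yl]cyclohexa-2,5-diene-1,4-dione F4, and hydrolysis under the conditions of step 9 should give 22.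

Step 7. The vinyllithium may be lost by β-elimination of lithium ethoxide (propyne formation) during or after the exchange, or it may attack the vinylogous ester carbonyl or deprotonate 12. The fallback sets out from dione 12 and comes back at target 22. Isopropenylmagnesium bromide (THF, −78 °C) should add to the same carbonyl to give 4-hydroxy-2-[(E)-nonadec-14-en-1-yl]-3-(propan-2-yloxy)-4-(prop-1-en-2-yl)cyclobut-2-en-1-one F5. Thermolysis and Ag2O oxidation as in step 8 should give 5-methyl-2-[(E)-nonadec-14-en-1-yl]-3-(propan-2-yloxy)cyclohexa-2,5-diene-1,4-dione F6, which lacks only the oxygen on the ring CH. Nucleophilic epoxidation (H2O2, Na2CO3, aq. dioxane, 0 °C) of its only non-alkoxylated quinone double bond should give the 5,6-epoxide of F6, 1-methyl-4-[(E)-nonadec-14-en-1-yl]-3-(propan-2-yloxy)-7-oxabicyclo[4.1.0]hept-3-ene-2,5-dione F7. Aqueous NaOH should open the epoxide by deprotonation α to the carbonyl (E1cB) to 2-hydroxy-3-methyl-6-[(E)-nonadec-14-en-1-yl]-5-(propan-2-yloxy)cyclohexa-2,5-diene-1,4-dione F8, and continued heating in the same base should hydrolyse the isopropyl vinylogous ester to 22.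

Step 6. The dehydrobromination may give poor Z/E control and the isomers may not separate; any E bromide carried on would give a lithium reagent that eliminates. The fallback fixes the geometry by an anti addition; it sets out from purchased ethoxyacetylene F9 and comes back at vinyllithium 16 in step 7. Deprotonation (n-BuLi, THF, −78 °C) and methylation (MeI) should give 1-ethoxyprop-1-yne F10. Radical hydrostannylation (Bu3SnH, AIBN, 70 °C), a kinetic anti addition that places tin on the carbon remote from oxygen, should give (Z)-tributyl(1-ethoxyprop-1-en-2-yl)stannane F11 with tin cis to ethoxy. Tin–lithium exchange (n-BuLi, THF, −78 °C, retention) should then give 16.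

Further compounds
F1 | step 8 | 1,2,4,5-tetramethoxybenzene (purchased) | COc1cc(OC)c(OC)cc1OC
F2 | step 8 | 1,2,4,5-tetramethoxy-3-methylbenzene | COc1cc(OC)c(OC)c(C)c1OC
F3 | step 8 | 1,2,4,5-tetramethoxy-3-methyl-6-[(E)-nonadec-14-en-1-yl]benzene | COc1c(C)c(OC)c(OC)c(CCCCCCCCCCCCC/C=C/CCCC)c1OC
F4 | step 8 | 2,5-dimethoxy-3-methyl-6-[(E)-nonadec-14-en-1-yl]cyclohexa-2,5-diene-1,4-dione | COC1=C(C)C(=O)C(OC)=C(CCCCCCCCCCCCC/C=C/CCCC)C1=O
F5 | step 7 | 4-hydroxy-2-[(E)-nonadec-14-en-1-yl]-3-(propan-2-yloxy)-4-(prop-1-en-2-yl)cyclobut-2-en-1-one (racemic) | CC(=C)C1(O)C(OC(C)C)=C(CCCCCCCCCCCCC/C=C/CCCC)C1=O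
F6 | step 7 | 5-methyl-2-[(E)-nonadec-14-en-1-yl]-3-(propan-2-yloxy)cyclohexa-2,5-diene-1,4-dione | CC1=CC(=O)C(CCCCCCCCCCCCC/C=C/CCCC)=C(OC(C)C)C1=O
F7 | step 7 | 1-methyl-4-[(E)-nonadec-14-en-1-yl]-3-(propan-2-yloxy)-7-oxabicyclo[4.1.0]hept-3-ene-2,5-dione (racemic) | CC12OC1C(=O)C(CCCCCCCCCCCCC/C=C/CCCC)=C(OC(C)C)C2=O
F8 | step 7 | 2-hydroxy-3-methyl-6-[(E)-nonadec-14-en-1-yl]-5-(propan-2-yloxy)cyclohexa-2,5-diene-1,4-dione | CC1=C(O)C(=O)C(CCCCCCCCCCCCC/C=C/CCCC)=C(OC(C)C)C1=O
F9 | step 6 | ethoxyacetylene (purchased) | CCOC#C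
F10 | step 6 | 1-ethoxyprop-1-yne | CCOC#CC
F11 | step 6 | (Z)-tributyl(1-ethoxyprop-1-en-2-yl)stannane | CCO/C=C(/C)[Sn](CCCC)(CCCC)CCCC
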